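**Retrosynthetic overview**

- The plan rests on one structural fact: the pyranone ring of the coumarin (O1, C2, C3, C4, C4a, C8a) is fused to the benzene ring at C4a, the carbon para to the C7 methoxy group and the most electron-rich position of that ring.
- Last disconnections: the Si–O bond at C1′, the C2′ ester C–O bond ((R)-2-methylbutanoic acid) and the C2′/C3′ acetonide, leaving a protected 6-substituted 7-methoxycoumarin.
- Key disconnection: C4–C4a, by gold-catalysed 6-endo-dig hydroarylation of an aryl propiolate. The pyranone is the only ring formed in the route and it is formed last.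
- The propiolate comes from a phenol whose side chain is attached at the aryl–C1′ bond by Felkin–Anh addition of an aryllithium to (4S)-2,2,5,5-tetramethyl-1,3-dioxolane-4-carbaldehyde.
- The aldehyde derives from methyl (R)-glycerate acetonide (C2′ from the chiral pool); the aryllithium derives from 4-bromo-3-methoxyphenol.

Key step: step 9

Locants: C1′ is the benzylic carbinol carbon, C2′ the ester-bearing carbon, C3′ the tertiary carbinol carbon; ring atoms carry coumarin numbering.

**Step 1**
Reactants: 1 methyl (R)-2,2-dimethyl-1,3-dioxolane-4-carboxylate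
Product: 2 2-[(4R)-2,2-dimethyl-1,3-dioxolan-4-yl]propan-2-ol
Conditions: MeMgBr (3 equiv), THF, 0 °C → rt; aqueous work-up
Reagents that add atoms: methylmagnesium bromide, C[Mg]Br
Why: Double Grignard addition to the ester gives the tertiary carbinol without breaking any bond at the stereocentre, and the acetonide is inert to MeMgBr.

**Step 2**
Reactants: 2 2-[(4R)-2,2-dimethyl-1,3-dioxolan-4-yl]propan-2-ol
Product: 3 [(4R)-2,2,5,5-tetramethyl-1,3-dioxolan-4-yl]methanol
Conditions: camphorsulfonic acid (5 mol%), CH2Cl2, rt, equilibration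
Reagents that add atoms: none
Why: Acid-catalysed acetonide migration (intramolecular transketalisation) under thermodynamic control should favour the more substituted dioxolane through the gem-dialkyl effect while freeing the unhindered primary hydroxyl, and the C4–O bond is never broken, so the stereocentre is retained.

**Step 3**
Reactants: 3 [(4R)-2,2,5,5-tetramethyl-1,3-dioxolan-4-yl]methanol
Product: 4 (4S)-2,2,5,5-tetramethyl-1,3-dioxolane-4-carbaldehyde
Conditions: (COCl)2, DMSO, CH2Cl2, −78 °C; then Et3N, −78 → 0 °C; used crude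
Reagents that add atoms: none
Why: Swern oxidation stops at the aldehyde and at low temperature should not epimerise the α-alkoxy stereocentre, whose descriptor changes from R to S only through the change in substituent priorities.

**Step 4**
Reactants: 5 4-bromo-3-methoxyphenol
Product: 6 4-(benzyloxy)-1-bromo-2-methoxybenzene
Conditions: BnBr, K2CO3, DMF, rt
Reagents that add atoms: benzyl bromide, BrCc1ccccc1
Why: Williamson ether synthesis masks the acidic phenol before the halogen–lithium exchange.

**Step 5**
Reactants: 6 4-(benzyloxy)-1-bromo-2-methoxybenzene; 4 (4S)-2,2,5,5-tetramethyl-1,3-dioxolane-4-carbaldehyde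
Product: 8 (R)-[4-(benzyloxy)-2-methoxyphenyl][(4R)-2,2,5,5-tetramethyl-1,3-dioxolan-4-yl]methanol, via aryllithium 7 (not isolated)
Conditions: n-BuLi (1.05 equiv), THF, −78 °C; then 4 (1.2 equiv), −78 °C; aqueous work-up; chromatography
Reagents that add atoms: none
Why: Bromine–lithium exchange outpaces ortho-lithiation at −78 °C, and 1,2-addition of the aryllithium to the α-alkoxy aldehyde should follow the Felkin–Anh (polar) model, the aryl group entering anti to the C4–O3 bond and past C4–H instead of the quaternary C5, which sets C1′ as R, anti to the C2′ oxygen.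

**Step 6**
Reactants: 8 (R)-[4-(benzyloxy)-2-methoxyphenyl][(4R)-2,2,5,5-tetramethyl-1,3-dioxolan-4-yl]methanol
Product: 9 {(R)-[4-(benzyloxy)-2-methoxyphenyl][(4R)-2,2,5,5-tetramethyl-1,3-dioxolan-4-yl]methoxy}(tert-butyl)dimethylsilane
Conditions: TBSOTf (1.3 equiv), 2,6-lutidine, CH2Cl2, −78 → 0 °C
Reagents that add atoms: tert-butyldimethylsilyl trifluoromethanesulfonate, CC(C)(C)[Si](C)(C)OS(=O)(=O)C(F)(F)F
Why: Silylation of a hindered secondary alcohol with the silyl triflate and a non-nucleophilic base is reliable, and the cold, short exposure should leave the acetonide untouched.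

**Step 7**
Reactants: 9 {(R)-[4-(benzyloxy)-2-methoxyphenyl][(4R)-2,2,5,5-tetramethyl-1,3-dioxolan-4-yl]methoxy}(tert-butyl)dimethylsilane
Product: 10 4-{(R)-[(tert-butyldimethylsilyl)oxy][(4R)-2,2,5,5-tetramethyl-1,3-dioxolan-4-yl]methyl}-3-methoxyphenol
Conditions: H2 (1 atm), Pd/C (10 wt%), EtOAc, rt
Reagents that add atoms: none
Why: Hydrogenolysis of the aryl benzyl ether over Pd/C in neutral EtOAc should spare the hindered secondary benzylic silyl ether and the acetonide.

**Step 8**
Reactants: 10 4-{(R)-[(tert-butyldimethylsilyl)oxy][(4R)-2,2,5,5-tetramethyl-1,3-dioxolan-4-yl]methyl}-3-methoxyphenol; 11 propiolic acid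
Product: 12 4-{(R)-[(tert-butyldimethylsilyl)oxy][(4R)-2,2,5,5-tetramethyl-1,3-dioxolan-4-yl]methyl}-3-methoxyphenyl prop-2-ynoate
Conditions: 11 (1.5 equiv), DCC (1.5 equiv), DMAP (5 mol%), CH2Cl2, −20 → 0 °C
Reagents that add atoms: none
Why: Carbodiimide (Steglich-type) esterification of the phenol, run cold with little DMAP to limit conjugate addition to the propiolate.

**Step 9**
Reactants: 12 4-{(R)-[(tert-butyldimethylsilyl)oxy][(4R)-2,2,5,5-tetramethyl-1,3-dioxolan-4-yl]methyl}-3-methoxyphenyl prop-2-ynoate
Product: 13 6-{(R)-[(tert-butyldimethylsilyl)oxy][(4R)-2,2,5,5-tetramethyl-1,3-dioxolan-4-yl]methyl}-7-methoxy-2H-chromen-2-one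
Conditions: Ph3PAuCl (5 mol%), AgSbF6 (5 mol%), 4 Å MS, CH2Cl2, rt (ClCH2CH2Cl, 50 °C if slow)
Reagents that add atoms: none
Why: The cation Ph3PAu+ (monovalent gold, freed from Ph3PAuCl by AgSbF6) binds the terminal alkyne of 12 and makes its terminal carbon electrophilic; the arene carbon ortho to the ester oxygen and para to the methoxy group attacks it anti to gold, the Wheland intermediate rearomatises, and protodeauration of the 3-aurated coumarin releases 13 and the catalyst. The closest known reaction type is the gold-catalysed intramolecular hydroarylation of aryl alkynoates to coumarins. The pyranone ring closes in the 6-endo-dig mode with formation of the C4–C4a bond. No stereocentre is created, and C1′ and the dioxolane C4 take no part. The step needs regioselectivity between the two carbons ortho to the ester oxygen: the one used is activated by the para methoxy group and flanked only by hydrogen, whereas the other sits between the two oxygen substituents and is crowded. The neutral, anhydrous conditions should leave the silyl ether and the acetonide intact.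

**Step 10**
Reactants: 13 6-{(R)-[(tert-butyldimethylsilyl)oxy][(4R)-2,2,5,5-tetramethyl-1,3-dioxolan-4-yl]methyl}-7-methoxy-2H-chromen-2-one
Product: 14 6-{(1R,2R)-1-[(tert-butyldimethylsilyl)oxy]-2,3-dihydroxy-3-methylbutyl}-7-methoxy-2H-chromen-2-one
Conditions: AcOH/H2O (4:1), 40 °C, stopped at full conversion
Reagents that add atoms: none
Why: Mild acid-catalysed acetal hydrolysis, in which the dioxolane should open well before the hindered secondary TBS ether is attacked and the coumarin lactone is stable.

**Step 11**
Reactants: 14 6-{(1R,2R)-1-[(tert-butyldimethylsilyl)oxy]-2,3-dihydroxy-3-methylbutyl}-7-methoxy-2H-chromen-2-one; 15 (R)-2-methylbutanoic acid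
Product: 16 (1R,2R)-1-[(tert-butyldimethylsilyl)oxy]-3-hydroxy-1-(7-methoxy-2-oxo-2H-chromen-6-yl)-3-methylbutan-2-yl (2R)-2-methylbutanoate
Conditions: 15 (2 equiv), DCC (2 equiv), DMAP (0.3 equiv), CH2Cl2, 0 °C → rt
Reagents that add atoms: none
Why: Steglich esterification acylates only the secondary C2′ hydroxyl because the tertiary C3′ hydroxyl is inert under these conditions, and the near-neutral medium at low temperature should preserve the α-stereocentre of the acid and avoid silyl migration.

**Step 12**
Reactants: 16 (1R,2R)-1-[(tert-butyldimethylsilyl)oxy]-3-hydroxy-1-(7-methoxy-2-oxo-2H-chromen-6-yl)-3-methylbutan-2-yl (2R)-2-methylbutanoate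
Product: 17 (1R,2R)-1,3-dihydroxy-1-(7-methoxy-2-oxo-2H-chromen-6-yl)-3-methylbutan-2-yl (2R)-2-methylbutanoate
Conditions: HF·pyridine, pyridine, THF, 0 °C → rt
Reagents that add atoms: none
Why: Fluoride-mediated desilylation under buffered, slightly acidic conditions is chosen over basic fluoride sources so that the C2′ ester should not migrate to the neighbouring hydroxyls and the lactone should not open.

**Compound list**

1 | methyl (R)-2,2-dimethyl-1,3-dioxolane-4-carboxylate | CC1(C)O[C@H](CO1)C(=O)OC | starting material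
2 | 2-[(4R)-2,2-dimethyl-1,3-dioxolan-4-yl]propan-2-ol | CC1(C)O[C@H](CO1)C(C)(C)O | intermediate
3 | [(4R)-2,2,5,5-tetramethyl-1,3-dioxolan-4-yl]methanol | CC1(C)O[C@H](CO)C(C)(C)O1 | intermediate
4 | (4S)-2,2,5,5-tetramethyl-1,3-dioxolane-4-carbaldehyde | CC1(C)O[C@H](C=O)C(C)(C)O1 | intermediate
5 | 4-bromo-3-methoxyphenol | COc1cc(O)ccc1Br | starting material
6 | 4-(benzyloxy)-1-bromo-2-methoxybenzene | COc1cc(OCc2ccccc2)ccc1Br | intermediate
7 | [4-(benzyloxy)-2-methoxyphenyl]lithium (not isolated) | [Li]c1ccc(OCc2ccccc2)cc1OC | intermediate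
8 | (R)-[4-(benzyloxy)-2-methoxyphenyl][(4R)-2,2,5,5-tetramethyl-1,3-dioxolan-4-yl]methanol | CC1(C)O[C@H]([C@H](O)c2ccc(OCc3ccccc3)cc2OC)C(C)(C)O1 | intermediate
9 | {(R)-[4-(benzyloxy)-2-methoxyphenyl][(4R)-2,2,5,5-tetramethyl-1,3-dioxolan-4-yl]methoxy}(tert-butyl)dimethylsilane | CC1(C)O[C@H]([C@H](O[Si](C)(C)C(C)(C)C)c2ccc(OCc3ccccc3)cc2OC)C(C)(C)O1 | intermediate
10 | 4-{(R)-[(tert-butyldimethylsilyl)oxy][(4R)-2,2,5,5-tetramethyl-1,3-dioxolan-4-yl]methyl}-3-methoxyphenol | CC1(C)O[C@H]([C@H](O[Si](C)(C)C(C)(C)C)c2ccc(O)cc2OC)C(C)(C)O1 | intermediate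
11 | propiolic acid | C#CC(=O)O | starting material
12 | 4-{(R)-[(tert-butyldimethylsilyl)oxy][(4R)-2,2,5,5-tetramethyl-1,3-dioxolan-4-yl]methyl}-3-methoxyphenyl prop-2-ynoate | CC1(C)O[C@H]([C@H](O[Si](C)(C)C(C)(C)C)c2ccc(OC(=O)C#C)cc2OC)C(C)(C)O1 | intermediate
13 | 6-{(R)-[(tert-butyldimethylsilyl)oxy][(4R)-2,2,5,5-tetramethyl-1,3-dioxolan-4-yl]methyl}-7-methoxy-2H-chromen-2-one | CC1(C)O[C@H]([C@H](O[Si](C)(C)C(C)(C)C)c2cc3ccc(=O)oc3cc2OC)C(C)(C)O1 | intermediate
14 | 6-{(1R,2R)-1-[(tert-butyldimethylsilyl)oxy]-2,3-dihydroxy-3-methylbutyl}-7-methoxy-2H-chromen-2-one | O[C@H]([C@H](O[Si](C)(C)C(C)(C)C)c1cc2ccc(=O)oc2cc1OC)C(C)(C)O | intermediate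
15 | (R)-2-methylbutanoic acid | CC[C@@H](C)C(=O)O | starting material
16 | (1R,2R)-1-[(tert-butyldimethylsilyl)oxy]-3-hydroxy-1-(7-methoxy-2-oxo-2H-chromen-6-yl)-3-methylbutan-2-yl (2R)-2-methylbutanoate | CC[C@@H](C)C(=O)O[C@H]([C@H](O[Si](C)(C)C(C)(C)C)c1cc2ccc(=O)oc2cc1OC)C(C)(C)O | intermediate
17 | (1R,2R)-1,3-dihydroxy-1-(7-methoxy-2-oxo-2H-chromen-6-yl)-3-methylbutan-2-yl (2R)-2-methylbutanoate | CC[C@@H](C)C(=O)O[C@H]([C@H](O)c1cc2ccc(=O)oc2cc1OC)C(C)(C)O | target

**Step count**

Total step count: 12.
Longest linear sequence: 11 steps (steps 1–3 and 5–12, from 1 to 17).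

**Steps most likely to fail**

Step 9. The aryl ester must adopt its less favoured conformation for the alkyne to reach the ring, so cyclisation may be slow. Alkyne hydration, ester cleavage or acid-induced loss of the acetonide could then compete, and attack at the carbon between the two oxygens would erode regioselectivity. The fallback sets out from phenol 10 and comes back at 13, and step 8 is then not needed. Magnesium-mediated ortho-formylation of 10 (MgCl2, Et3N, paraformaldehyde, MeCN, reflux) should place the formyl group at the free ortho carbon para to the methoxy group and give the salicylaldehyde F1. Heating F1 with ethyl (triphenylphosphoranylidene)acetate in N,N-diethylaniline at reflux should give the ethyl (E)-cinnamate F2 (formed in the flask), which isomerises thermally and lactonises with loss of ethanol to 13.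

Step 5. Facial selectivity in the aryllithium addition may be poor if lithium chelates the carbonyl oxygen and O3 of the dioxolane, giving much of the C1′ epimer. The fallback sets out from 8 as the mixture of C1′ epimers and comes back at 8 as a single isomer. Dess–Martin oxidation (CH2Cl2, NaHCO3, rt) should give the aryl ketone F3. Reduction with Zn(BH4)2 in Et2O at −40 °C under chelation control, with zinc bridging the ketone oxygen and O3 and hydride entering from the side of C4–H, should return the anti alcohol 8 with C1′ R. Chelation-controlled reduction of the ketone gives the same diastereomer as Felkin–Anh addition to the aldehyde.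

Step 10. The acid needed to open the hindered tetrasubstituted dioxolane may also cleave the benzylic silyl ether before hydrolysis is complete. The fallback sets out from 13 and comes back at 14. Both protecting groups are removed on purpose (1 M aq. HCl/THF, rt) to give the triol F4. Silylation with TBSCl and imidazole in DMF at 0 °C should then take place at the benzylic C1′ hydroxyl, which is flanked by the planar arene, in preference to the C2′ hydroxyl, which is neopentyl-like next to the fully substituted C3′, and so deliver 14.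

**Further compounds**

F1 | step 9 | 5-{(R)-[(tert-butyldimethylsilyl)oxy][(4R)-2,2,5,5-tetramethyl-1,3-dioxolan-4-yl]methyl}-2-hydroxy-4-methoxybenzaldehyde | CC1(C)O[C@H]([C@H](O[Si](C)(C)C(C)(C)C)c2cc(C=O)c(O)cc2OC)C(C)(C)O1
F2 | step 9 | ethyl (2E)-3-(5-{(R)-[(tert-butyldimethylsilyl)oxy][(4R)-2,2,5,5-tetramethyl-1,3-dioxolan-4-yl]methyl}-2-hydroxy-4-methoxyphenyl)prop-2-enoate | CC1(C)O[C@H]([C@H](O[Si](C)(C)C(C)(C)C)c2cc(/C=C/C(=O)OCC)c(O)cc2OC)C(C)(C)O1
F3 | step 5 | [4-(benzyloxy)-2-methoxyphenyl][(4S)-2,2,5,5-tetramethyl-1,3-dioxolan-4-yl]methanone | CC1(C)O[C@H](C(=O)c2ccc(OCc3ccccc3)cc2OC)C(C)(C)O1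
F4 | step 10 | 7-methoxy-6-[(1R,2R)-1,2,3-trihydroxy-3-methylbutyl]-2H-chromen-2-one | O[C@H]([C@H](O)c1cc2ccc(=O)oc2cc1OC)C(C)(C)O
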